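Product came slowly in the summer run: at 3.00 min it stood at 10.0 % of the charge, while the starting material had lost 42.9 %. The summer run is this same flask, followed so far.

| flask | starting material | partner | free catalyst | second catalyst | remark |
|---|---|---|---|---|---|
| summer | 0.40 M | 0.42 M | 4 mM | 20 mM | the very flask that is asked about, followed so far |
| flask | 0.40 M | 0.420 M | 4.0 mM | 20 mM |  |

summer run (percent of the starting material charged)

| time / min | product / % | starting material / % |
|---|---|---|
| 0.500 | 0 | 89.6 |
| 1.00 | 1.0 | 81.6 |
| 1.50 | 3.5 | 74.3 |
| 2.00 | 4.7 | 68.0 |
| 2.50 | 7.8 | 63.1 |
| 3.00 | 10.0 | 57.1 |

(each reading ± 0.5 percentage points)

- "the catalyst" is free catalyst with its forms; second catalyst is a second catalyst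
- no earlier run changes the charge of free catalyst; that part of a forecast is a guess
- no earlier run changes the charge of partner; that part of a forecast is a guess

- factor on the rate of making product when 20 % of the starting material are converted if partner is charged twice over
- factor on the rate when 20 % of the starting material are converted if free catalyst is charged at 20 mM instead

I counted whatever had left the starting material without being product as a pool, 32.9 % of the charge at 3.00 min. Two times then mattered. The filling time, read between readings, was 1.11 min to reach 20 % conversion. The drain time, the mean pool divided by the rate of making product, read 6.36 min between 1.50 min and 3.00 min. It was longer than the filling time, so I reckoned the pool's loss during filling from their ratio.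

I took the pool to average about half its final size while filling, so I reckoned it had lost 8.73 % of itself by 20 % conversion. By my reckoning, the rate there was 0.0287 min⁻¹ of the charge. If the drain time stayed as it was, I reckoned that faster filling could raise the rate by a factor of about 1.10. Whether partner alters the drain time I could not read from one run.

The forecast gave 1.05 for partner and 1.1 for free catalyst, since “more partner or free catalyst only gets there sooner”. My figure held the drain time fixed and was one number for both changes, where the forecast gave two.

    starting material + free catalyst ⇌ free catalyst + open intermediate (K = 2.30, k = 54.0 M⁻¹ min⁻¹)
    second catalyst + open intermediate ⇌ catalyst intermediate (K = 10.0 M⁻¹, k = 8.40 M⁻¹ min⁻¹)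
    partner + catalyst intermediate → second catalyst + product (k = 120 M⁻¹ min⁻¹)
    starting material + free catalyst → spent catalyst (k = 0.0620 M⁻¹ min⁻¹)

Twice the partner gave 1.02, and 20 mM of free catalyst gave 1.01, both less than my 1.10. In this flask, 20 % conversion came at 1.10 min, with product forming at 0.0293 min⁻¹ of the charge. At 15.0 min, partner was down to 38.1 % of its charge and the open intermediate, nearly all of the pool, stood at 19.0 %. Divided by the drain time, that amount gives 0.0299 min⁻¹, and a little later, at 15.6 min, this flask made product at 0.0283 min⁻¹ of the charge.

All runs stem from a simulated flask for substances that don't exist; the scatter is artificial.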